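## Retrosynthetic overview
1. Target 26 comes from ester 25 by saponification. 25 comes from chromene 23 by a catalyst-controlled dearomative C8-prenylation, which sets the quaternary centre.
2. 23 comes from acylphloroglucinol 20 and prenal; the 2H-pyran closes on the only non-chelated OH.
3. Key step: 20 comes from cyclopentanetrione 13 and diazoketone 17. The diazo carbon is inserted into the C(O)–C(O) bond (ring expansion 5 → 6), and aromatisation drives the reaction.
4. 13 comes from methyl ketone 10 and dimethyl oxalate. 10 comes from iodide 7 and pentane-2,4-dione. 7 comes from an Evans deconjugative alkylation of a senecioyl imide with γ-bromotiglate 2, which sets the side-chain centre.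
5. Ring order: cyclopentenedione, then the six-membered carbocycle (by expansion), then the 2H-pyran, then dearomatisation to the cyclohexadienone.

Assumption: the CIP label of the ring carbon refers to the enol tautomer drawn in the target SMILES, and (R)-2-methylbutanoic acid is bought as the single enantiomer.

## Route

Step 1
Reactants: 1 methyl (E)-2-methylbut-2-enoate
Product: 2 methyl (E)-4-bromo-2-methylbut-2-enoate
Conditions: NBS (1.05 equiv), AIBN (2 mol %), PhCF3, reflux; distillation
Reagents that add atoms: N-bromosuccinimide O=C1CCC(=O)N1Br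
Why: Wohl–Ziegler allylic bromination goes mainly at the γ-methyl group through the ester-conjugated allyl radical, keeps the E geometry, and the minor 2-(bromomethyl) isomer is removed by distillation.

Step 2
Reactants: 3 3-methylbut-2-enoyl chloride
Product: 4 (4S)-4-benzyl-3-(3-methylbut-2-enoyl)-1,3-oxazolidin-2-one
Conditions: (S)-4-benzyloxazolidin-2-one, n-BuLi, THF, −78 °C; then 3, −78 → 0 °C
Reagents that add atoms: (4S)-4-benzyl-1,3-oxazolidin-2-one O=C1N[C@@H](Cc2ccccc2)CO1
Why: This is the standard N-acylation of a lithiated Evans auxiliary with an acid chloride, and no new stereocentre is formed.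

Step 3
Reactants: 4 (4S)-4-benzyl-3-(3-methylbut-2-enoyl)-1,3-oxazolidin-2-one; 2 methyl (E)-4-bromo-2-methylbut-2-enoate
Product: 5 methyl (2E,5S)-5-[(4S)-4-benzyl-2-oxo-1,3-oxazolidine-3-carbonyl]-2,6-dimethylhepta-2,6-dienoate
Conditions: NaHMDS (1.1 equiv), THF, −78 °C; then 2 (1.3 equiv), −78 → −40 °C
Reagents that add atoms: none
Why: In this Evans asymmetric alkylation in its deconjugative form, γ-deprotonation gives the chelated (Z)-dienolate, which is alkylated at the α-carbon anti to the benzyl group, creating the isopropenyl group and the C5 stereocentre (dr > 95:5 expected).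

Step 4
Reactants: 5 methyl (2E,5S)-5-[(4S)-4-benzyl-2-oxo-1,3-oxazolidine-3-carbonyl]-2,6-dimethylhepta-2,6-dienoate
Product: 6 methyl (2E,5S)-5-(hydroxymethyl)-2,6-dimethylhepta-2,6-dienoate
Conditions: NaBH4, THF/H2O (4:1), 0 °C → rt
Reagents that add atoms: none
Why: Borohydride cleaves the activated imide reductively but leaves the conjugated methyl ester untouched, and the α-centre is not epimerised.

Step 5
Reactants: 6 methyl (2E,5S)-5-(hydroxymethyl)-2,6-dimethylhepta-2,6-dienoate
Product: 7 methyl (2E,5S)-5-(iodomethyl)-2,6-dimethylhepta-2,6-dienoate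
Conditions: I2, PPh3, imidazole, CH2Cl2, 0 °C → rt
Reagents that add atoms: iodine II
Why: Appel-type (Garegg–Samuelsson) iodination of a primary alcohol takes place at the CH2 group and does not touch the neighbouring stereocentre or the alkenes.

Step 6
Reactants: 7 methyl (2E,5S)-5-(iodomethyl)-2,6-dimethylhepta-2,6-dienoate; 8 pentane-2,4-dione
Product: 10 methyl (2E,5S)-2-methyl-8-oxo-5-(prop-1-en-2-yl)non-2-enoate, via C-alkylated pentanedione 9 (not isolated)
Conditions: 8 (1.5 equiv), K2CO3 (2 equiv), DMF, 60 °C; then MeOH, 65 °C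
Reagents that add atoms: none
Why: The soft acetylacetonate is C-alkylated by the primary iodide without touching the enoate, and base-catalysed retro-Claisen deacetylation in methanol then gives the methyl ketone (classical alkylation–cleavage ketone synthesis).

Step 7
Reactants: 10 methyl (2E,5S)-2-methyl-8-oxo-5-(prop-1-en-2-yl)non-2-enoate; 11 dimethyl oxalate
Product: 13 methyl (2E,5R)-5-[(2-hydroxy-3,5-dioxocyclopent-1-en-1-yl)methyl]-2,6-dimethylhepta-2,6-dienoate, via acylpyruvate 12 (not isolated)
Conditions: 11 (1.05 equiv), NaOMe (2.2 equiv), MeOH, 0 → 65 °C; cold 1 M HCl work-up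
Reagents that add atoms: none
Why: A crossed Claisen condensation at the methyl group followed by a Dieckmann-type closure from the α′-methylene is the classical route from 2-alkanones to 3-alkylcyclopentane-1,2,4-triones, and the side-chain centre is not acidic.

Step 8
Reactants: 14 (R)-2-methylbutanoic acid; 15 (trimethylsilyl)diazomethane
Product: 17 (R)-1-diazo-3-methylpentan-2-one, via acid chloride 16 (not isolated)
Conditions: (COCl)2, cat. DMF, CH2Cl2, 0 °C → rt; evaporate; 15, THF/MeCN, 0 °C
Reagents that add atoms: none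
Why: This is the Arndt–Eistert-type acylation of a diazoalkane, run without amine base so that no ketene forms and the α-stereocentre from the chiral pool is kept.

Step 9
Reactants: 13 methyl (2E,5R)-5-[(2-hydroxy-3,5-dioxocyclopent-1-en-1-yl)methyl]-2,6-dimethylhepta-2,6-dienoate; 17 (R)-1-diazo-3-methylpentan-2-one
Product: 20 methyl (2E,5R)-2,6-dimethyl-5-({2,4,6-trihydroxy-3-[(2R)-2-methylbutanoyl]phenyl}methyl)hepta-2,6-dienoate, via TMS enol ether 18 (not isolated), via aryl TMS ether 19 (not isolated)
Conditions: TMSOTf (1.1 equiv), 2,6-lutidine (1.1 equiv), CH2Cl2, −78 → 0 °C; then 17 (1.3 equiv), Sc(OTf)3 (10 mol %), −40 → 0 °C; MeOH/aq NaHCO3 work-up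
Reagents that add atoms: none
Why: Proposed new method: a one-carbon ring expansion of a cyclopentane-1,2,4-trione by formal insertion of an acyldiazomethane carbon into its C(O)–C(O) bond, in which transient O-silylation removes the acidic enol proton that would otherwise destroy 17 and leaves ring C3=O as the only ketone that is not a vinylogous ester, Sc(III) activates that carbonyl, the diazo carbon adds, and the sp2 oxygen-bearing ring carbon C2 migrates with loss of N2 in preference to the acyl-deactivated CH2, so the five-membered ring becomes a 2-acylcyclohexenedione that tautomerises irreversibly to the phenol without forming or touching any stereocentre; the closest known reaction types are the Büchner–Curtius–Schlotterbeck/Tiffeneau–Demjanov-type homologation of ketones with α-diazocarbonyl compounds and the Eistert ring expansion of isatins and indane-1,2,3-trione.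

Step 10
Reactants: 20 methyl (2E,5R)-2,6-dimethyl-5-({2,4,6-trihydroxy-3-[(2R)-2-methylbutanoyl]phenyl}methyl)hepta-2,6-dienoate; 21 3-methylbut-2-enal
Product: 23 methyl (2E,5R)-5-({5,7-dihydroxy-2,2-dimethyl-6-[(2R)-2-methylbutanoyl]-2H-chromen-8-yl}methyl)-2,6-dimethylhepta-2,6-dienoate, via o-quinone methide 22 (not isolated)
Conditions: 21 (1.5 equiv), EDDA (20 mol %), toluene, 90 °C
Reagents that add atoms: none
Why: Knoevenagel-type condensation at the only free ring CH followed by oxa-6π closure (chromenylation) uses the OH para to the acyl group, because it is the only non-chelated and most acidic hydroxyl, which places the pyran oxygen next to the alkyl-bearing carbon.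

Step 11
Reactants: 23 methyl (2E,5R)-5-({5,7-dihydroxy-2,2-dimethyl-6-[(2R)-2-methylbutanoyl]-2H-chromen-8-yl}methyl)-2,6-dimethylhepta-2,6-dienoate; 24 1-bromo-3-methylbut-2-ene
Product: 25 methyl (2E,5R)-5-({(8R)-7-hydroxy-2,2-dimethyl-6-[(2R)-2-methylbutanoyl]-8-(3-methylbut-2-en-1-yl)-5-oxo-5,8-dihydro-2H-chromen-8-yl}methyl)-2,6-dimethylhepta-2,6-dienoate
Conditions: 24 (1.2 equiv), N-spiro binaphthyl ammonium bromide bearing 3,3′-bis(3,4,5-trifluorophenyl) groups (5 mol %), CsOH·H2O (1.5 equiv), toluene/CH2Cl2 (4:1), −40 °C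
Reagents that add atoms: none
Why: Proposed new method: a catalyst-controlled dearomative C-prenylation by chiral ion-pair (phase-transfer) catalysis, in which the chelated acylphenolate of 23 is carried into the non-polar phase as a tight ion pair, the 3,3′-aryl walls of the C2-symmetric cation cover one face of the flat anion, and prenyl bromide alkylates C8 (the alkyl-bearing carbon flanked by two oxygens, C- over O-alkylation being favoured in the non-polar medium) by SN2 from the open face, so the quaternary (8R) centre is set by the catalyst because both existing stereocentres are remote, the catalyst antipode that gives 8R being fixed in one pair of test runs; the closest known reaction types are the base-mediated gem-prenylation of acylphloroglucinols (lupulone-type alkylative dearomatisation), phase-transfer alkylation of β-dicarbonyl compounds to quaternary centres, and phase-transfer-controlled alkylative dearomatisation–annulation of acylphloroglucinols.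

Step 12
Reactants: 25 methyl (2E,5R)-5-({(8R)-7-hydroxy-2,2-dimethyl-6-[(2R)-2-methylbutanoyl]-8-(3-methylbut-2-en-1-yl)-5-oxo-5,8-dihydro-2H-chromen-8-yl}methyl)-2,6-dimethylhepta-2,6-dienoate
Product: 26 (2E,5R)-5-({(8R)-7-hydroxy-2,2-dimethyl-6-[(2R)-2-methylbutanoyl]-8-(3-methylbut-2-en-1-yl)-5-oxo-5,8-dihydro-2H-chromen-8-yl}methyl)-2,6-dimethylhepta-2,6-dienoic acid
Conditions: LiOH (5 equiv), degassed THF/MeOH/H2O, 35 °C; 1 M HCl to pH 3 at 0 °C
Reagents that add atoms: lithium hydroxide [Li+].[OH-]
Why: During saponification of the enoate the β-triketone is present as its inert enolate, which protects the core from retro-Claisen cleavage and the acyl α-centre from epimerisation, while exclusion of air avoids hulupone-type oxidation.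

## Compound list
1 | methyl (E)-2-methylbut-2-enoate (methyl tiglate) | C/C=C(\C)C(=O)OC | starting material
2 | methyl (E)-4-bromo-2-methylbut-2-enoate | BrC/C=C(\C)C(=O)OC | intermediate
3 | 3-methylbut-2-enoyl chloride | CC(C)=CC(=O)Cl | starting material
4 | (4S)-4-benzyl-3-(3-methylbut-2-enoyl)-1,3-oxazolidin-2-one | CC(C)=CC(=O)N1[C@@H](Cc2ccccc2)COC1=O | intermediate
5 | methyl (2E,5S)-5-[(4S)-4-benzyl-2-oxo-1,3-oxazolidine-3-carbonyl]-2,6-dimethylhepta-2,6-dienoate | C=C(C)[C@H](C/C=C(\C)C(=O)OC)C(=O)N1[C@@H](Cc2ccccc2)COC1=O | intermediate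
6 | methyl (2E,5S)-5-(hydroxymethyl)-2,6-dimethylhepta-2,6-dienoate | C=C(C)[C@H](C/C=C(\C)C(=O)OC)CO | intermediate
7 | methyl (2E,5S)-5-(iodomethyl)-2,6-dimethylhepta-2,6-dienoate | C=C(C)[C@H](C/C=C(\C)C(=O)OC)CI | intermediate
8 | pentane-2,4-dione | CC(=O)CC(C)=O | starting material
9 | methyl (2E,5R)-5-(2-acetyl-3-oxobutyl)-2,6-dimethylhepta-2,6-dienoate | C=C(C)[C@H](C/C=C(\C)C(=O)OC)CC(C(C)=O)C(C)=O | intermediate
10 | methyl (2E,5S)-2-methyl-8-oxo-5-(prop-1-en-2-yl)non-2-enoate | C=C(C)[C@H](C/C=C(\C)C(=O)OC)CCC(C)=O | intermediate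
11 | dimethyl oxalate | COC(=O)C(=O)OC | starting material
12 | dimethyl (2E,5S)-2-methyl-8,10-dioxo-5-(prop-1-en-2-yl)undec-2-enedioate | C=C(C)[C@H](C/C=C(\C)C(=O)OC)CCC(=O)CC(=O)C(=O)OC | intermediate
13 | methyl (2E,5R)-5-[(2-hydroxy-3,5-dioxocyclopent-1-en-1-yl)methyl]-2,6-dimethylhepta-2,6-dienoate (enol of the 3-alkylcyclopentane-1,2,4-trione) | C=C(C)[C@H](C/C=C(\C)C(=O)OC)CC1=C(O)C(=O)CC1=O | intermediate
14 | (R)-2-methylbutanoic acid | CC[C@@H](C)C(=O)O | starting material
15 | (trimethylsilyl)diazomethane | C[Si](C)(C)C=[N+]=[N-] | starting material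
16 | (R)-2-methylbutanoyl chloride | CC[C@@H](C)C(=O)Cl | intermediate
17 | (R)-1-diazo-3-methylpentan-2-one | CC[C@@H](C)C(=O)C=[N+]=[N-] | intermediate
18 | methyl (2E,5R)-5-{[3,5-dioxo-2-(trimethylsilyloxy)cyclopent-1-en-1-yl]methyl}-2,6-dimethylhepta-2,6-dienoate | C=C(C)[C@H](C/C=C(\C)C(=O)OC)CC1=C(O[Si](C)(C)C)C(=O)CC1=O | intermediate
19 | methyl (2E,5R)-5-({4,6-dihydroxy-3-[(2R)-2-methylbutanoyl]-2-(trimethylsilyloxy)phenyl}methyl)-2,6-dimethylhepta-2,6-dienoate | C=C(C)[C@H](C/C=C(\C)C(=O)OC)Cc1c(O)cc(O)c(C(=O)[C@H](C)CC)c1O[Si](C)(C)C | intermediate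
20 | methyl (2E,5R)-2,6-dimethyl-5-({2,4,6-trihydroxy-3-[(2R)-2-methylbutanoyl]phenyl}methyl)hepta-2,6-dienoate | C=C(C)[C@H](C/C=C(\C)C(=O)OC)Cc1c(O)cc(O)c(C(=O)[C@H](C)CC)c1O | intermediate
21 | 3-methylbut-2-enal | CC(C)=CC=O | starting material
22 | methyl (2E,5R)-5-({2,4-dihydroxy-3-[(2R)-2-methylbutanoyl]-5-(3-methylbut-2-en-1-ylidene)-6-oxocyclohexa-1,3-dien-1-yl}methyl)-2,6-dimethylhepta-2,6-dienoate | C=C(C)[C@H](C/C=C(\C)C(=O)OC)CC1=C(O)C(C(=O)[C@H](C)CC)=C(O)C(=CC=C(C)C)C1=O | intermediate
23 | methyl (2E,5R)-5-({5,7-dihydroxy-2,2-dimethyl-6-[(2R)-2-methylbutanoyl]-2H-chromen-8-yl}methyl)-2,6-dimethylhepta-2,6-dienoate | C=C(C)[C@H](C/C=C(\C)C(=O)OC)Cc1c(O)c(C(=O)[C@H](C)CC)c(O)c2C=CC(C)(C)Oc12 | intermediate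
24 | 1-bromo-3-methylbut-2-ene (prenyl bromide) | CC(C)=CCBr | starting material
25 | methyl (2E,5R)-5-({(8R)-7-hydroxy-2,2-dimethyl-6-[(2R)-2-methylbutanoyl]-8-(3-methylbut-2-en-1-yl)-5-oxo-5,8-dihydro-2H-chromen-8-yl}methyl)-2,6-dimethylhepta-2,6-dienoate | C=C(C)[C@H](C/C=C(\C)C(=O)OC)C[C@]1(CC=C(C)C)C(O)=C(C(=O)[C@H](C)CC)C(=O)C2=C1OC(C)(C)C=C2 | intermediate
26 | (2E,5R)-5-({(8R)-7-hydroxy-2,2-dimethyl-6-[(2R)-2-methylbutanoyl]-8-(3-methylbut-2-en-1-yl)-5-oxo-5,8-dihydro-2H-chromen-8-yl}methyl)-2,6-dimethylhepta-2,6-dienoic acid (CNP0184919.1) | C=C(C)[C@H](C/C=C(\C)C(=O)O)C[C@]1(CC=C(C)C)C(O)=C(C(=O)[C@H](C)CC)C(=O)C2=C1OC(C)(C)C=C2 | target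

## Step count and risks
Total step count: 12. Longest linear sequence: 10 steps (1, 3, 4, 5, 6, 7, 9, 10, 11, 12).

**Step 7.** The ring CH2 of the product is itself acylated by oxalate, so the 1:1 stoichiometry may give mixtures and incomplete closure.
- The fallback sets out from 10 and drives the condensation on purpose with excess 11 (2.5 equiv) and NaOMe (3.5 equiv). This is the classical block-and-release protocol for 3-alkylcyclopentane-1,2,4-triones and gives the 4-methoxalyl trione F1.
- The exocyclic methoxalyl group is then removed hydrolytically (aq Na2CO3, 40 °C, retro-Claisen at the very electrophilic α-keto carbonyl).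
- The fallback comes back to the route at 13.

**Step 9 (new).** Three failure modes are foreseeable:
- the diazoketone may be consumed by O-alkylation;
- an epoxide may form instead of the shift;
- the CH2 group may migrate, which would give a 1,2,4-trioxygenated arene.

The fallback gives up the five-membered ring and builds the arene by a known polyketide-type Claisen sequence.
- It sets out from 10, whose kinetic lithium enolate (LiHMDS, THF, −78 °C) is acylated with acid chloride 16 to the β-diketone F2.
- Magnesium-mediated C-acylation (MgCl2, pyridine, methyl 3-chloro-3-oxopropanoate, CH2Cl2, 0 °C) gives the triacylmethane ester F3.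
- KOt-Bu (3.5 equiv, THF) closes the δ-keto ester in a Dieckmann-type cyclisation that aromatises.
- The fallback comes back to the route at 20.

**Step 11 (new).** Face selectivity of the ion pair may be low, and O-prenylation may compete.
- The fallback sets out from 23 and uses the known, uncatalysed alkylative dearomatisation (prenyl bromide, aqueous KOH, 0 °C, lupulone-type gem-alkylation).
- This gives 25 together with the (8S)-epimer F4.
- The two are diastereomers and are separated by preparative HPLC.
- The fallback comes back to the route at 25.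

## Further compounds
F1 | step 7 | methyl (2E,5R)-5-{[2-hydroxy-4-(2-methoxy-2-oxoacetyl)-3,5-dioxocyclopent-1-en-1-yl]methyl}-2,6-dimethylhepta-2,6-dienoate | C=C(C)[C@H](C/C=C(\C)C(=O)OC)CC1=C(O)C(=O)C(C(=O)C(=O)OC)C1=O
F2 | step 9 | methyl (2E,5S,11R)-2,11-dimethyl-8,10-dioxo-5-(prop-1-en-2-yl)tridec-2-enoate | C=C(C)[C@H](C/C=C(\C)C(=O)OC)CCC(=O)CC(=O)[C@H](C)CC
F3 | step 9 | methyl (2E,5S,11R)-9-(3-methoxy-3-oxopropanoyl)-2,11-dimethyl-8,10-dioxo-5-(prop-1-en-2-yl)tridec-2-enoate | C=C(C)[C@H](C/C=C(\C)C(=O)OC)CCC(=O)C(C(=O)CC(=O)OC)C(=O)[C@H](C)CC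
F4 | step 11 | methyl (2E,5R)-5-({(8S)-7-hydroxy-2,2-dimethyl-6-[(2R)-2-methylbutanoyl]-8-(3-methylbut-2-en-1-yl)-5-oxo-5,8-dihydro-2H-chromen-8-yl}methyl)-2,6-dimethylhepta-2,6-dienoate | C=C(C)[C@H](C/C=C(\C)C(=O)OC)C[C@@]1(CC=C(C)C)C(O)=C(C(=O)[C@H](C)CC)C(=O)C2=C1OC(C)(C)C=C2
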